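**Strategy.** The bicyclo[3.3.1]nonane core is disconnected at C1–C8, the bond between the two adjacent quaternary carbons of the cyclohexanone ring (C1, C8, C7, C6, C5, C9). The key step closes this ring by an intramolecular Michael addition of the prenyl-bearing enolate carbon C1 of a dearomatized acylphloroglucinol to a β,β-dimethyl enal tethered to C5. It exploits the 1,3-relationship of the nucleophilic carbons C1 and C5 across C9 in the trioxygenated ring (C1, C2, C3, C4, C5, C9) and sets C1 and the gem-dimethyl C8 in one operation. The precursor, a 4,4-disubstituted cyclohexadienone, arises from an aryl allyl ether by a Claisen–Cope relay. The enal carbonyl carbon later becomes the C7 methylene that receives the endo geranyl chain.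

Key step: step 14

Remark: core numbering is C1 (prenyl bridgehead), C2, C3 (aroyl), C4, C5 (geranyl bridgehead), C6, C7, C8 (CMe2), C9 (bridging C=O); ring A is the trioxygenated ring and ring B the cyclohexanone ring; geranyl = (2E)-3,7-dimethylocta-2,6-dien-1-yl, prenyl = 3-methylbut-2-en-1-yl, ArCO = 3,4-bis(triisopropylsilyloxy)benzoyl; CIP descriptors refer to the tautomers drawn.
Assumption: 1,3-bis(methoxymethoxy)benzene (12) is taken as a catalogue compound.

**Fragment syntheses**

Step 1
Reactants: 1 3,4-dihydroxybenzoic acid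
Product: 3 3,4-bis(triisopropylsilyloxy)benzoic acid, via tris-silylated ester 2 (not isolated)
Conditions: TIPSCl (3.3 equiv), imidazole, DMF, rt; then AcOH–THF–H2O, rt
Reagents that add atoms: chlorotriisopropylsilane, CC(C)[Si](Cl)(C(C)C)C(C)C
Why: Imidazole-mediated silylation should cover both phenols and the acid, and only the labile silyl ester is hydrolysed again, leaving a catechol protection that tolerates base and organometallics and is removed by fluoride.

Step 2
Reactants: 3 3,4-bis(triisopropylsilyloxy)benzoic acid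
Product: 4 3,4-bis(triisopropylsilyloxy)benzoyl chloride
Conditions: (COCl)2, DMF (cat.), CH2Cl2, 0 °C → rt; used crude
Reagents that add atoms: oxalyl chloride, ClC(=O)C(Cl)=O
Why: Acid chloride formation through the Vilsmeier-type chloroiminium species should not affect aryl silyl ethers.

Step 3
Reactants: 5 diethyl 2-(propan-2-ylidene)malonate
Product: 6 2-(propan-2-ylidene)propane-1,3-diol
Conditions: i-Bu2AlH (4.5 equiv), CH2Cl2, −78 → 0 °C; aq. Rochelle salt
Reagents that add atoms: none
Why: 1,2-Hydride reduction of both esters should give the symmetric bis-allylic diol, the tetrasubstituted alkene being hindered toward conjugate reduction.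

Step 4
Reactants: 6 2-(propan-2-ylidene)propane-1,3-diol
Product: 7 2-(hydroxymethyl)-3-methylbut-2-enal
Conditions: MnO2 (activated, excess), CH2Cl2, rt, stopped at mono-oxidation
Reagents that add atoms: none
Why: Allylic oxidation with manganese dioxide; the two CH2OH groups are equivalent, and the second oxidation is expected to be slower because the alkene is then conjugated with an aldehyde.

Step 5
Reactants: 8 5-bromo-2-methylpent-2-ene
Product: 9 6-methylhept-5-en-1-yne
Conditions: LiC≡CH·H2N(CH2)2NH2, DMSO, 10 °C → rt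
Reagents that add atoms: lithium acetylide (ethylenediamine complex), [Li]C#C
Why: SN2 alkylation of the acetylide by an unhindered primary bromide.

Step 6
Reactants: 9 6-methylhept-5-en-1-yne
Product: 11 (1E)-1-iodo-2,6-dimethylhepta-1,5-diene, via alkenylalane 10 (not isolated)
Conditions: Me3Al (2 equiv), Cp2ZrCl2 (0.2 equiv), CH2Cl2, 0 °C → rt; then I2, THF, −30 → 0 °C
Reagents that add atoms: trimethylaluminium, C[Al](C)C; iodine, II
Why: Negishi carboalumination adds methyl and aluminium syn across the terminal alkyne with methyl on the internal carbon, and iodinolysis of the C–Al bond with retention should give the E iodide.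

**Main line**

Step 7
Reactants: 12 1,3-bis(methoxymethoxy)benzene; 13 geranyl bromide
Product: 15 2-geranyl-1,3-bis(methoxymethoxy)benzene, via aryllithium 14 (not isolated)
Conditions: n-BuLi (1.1 equiv), THF, 0 °C; then 13, CuI (10 mol %), −78 °C → rt
Reagents that add atoms: none
Why: Directed ortho-metalation occurs at the carbon flanked by both OMOM groups, and SN2 displacement of the primary allylic bromide should keep the E geometry.

Step 8
Reactants: 15 2-geranyl-1,3-bis(methoxymethoxy)benzene
Product: 17 4-geranyl-3,5-bis(methoxymethoxy)phenol, via arylboronate 16 (not isolated)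
Conditions: [Ir(OMe)(cod)]2 (1.5 mol %), 4,4′-di-tert-butyl-2,2′-bipyridine (3 mol %), B2pin2 (1.0 equiv), THF, 65 °C; then aq. H2O2, NaOH, 0 °C
Reagents that add atoms: hydrogen peroxide, OO
Why: Iridium-catalysed C–H borylation is sterically controlled and should select the only aryl C–H with no ortho substituent (para to geranyl); alkaline peroxide then converts C–B into C–OH without touching trisubstituted alkenes.

Step 9
Reactants: 17 4-geranyl-3,5-bis(methoxymethoxy)phenol; 18 prenyl bromide
Product: 20 4-geranyl-3,5-bis(methoxymethoxy)-2-prenylphenol, via sodium phenolate 19 (not isolated)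
Conditions: NaH (1.05 equiv), toluene, 0 °C; then 18 (1.1 equiv), rt
Reagents that add atoms: none
Why: Ortho C-alkylation of a sodium phenolate contact ion pair in a non-polar solvent; the two ortho positions are equivalent and the para position is blocked.

Step 10
Reactants: 20 4-geranyl-3,5-bis(methoxymethoxy)-2-prenylphenol; 4 3,4-bis(triisopropylsilyloxy)benzoyl chloride
Product: 22 [3-geranyl-6-hydroxy-2,4-bis(methoxymethoxy)-5-prenylphenyl][3,4-bis(triisopropylsilyloxy)phenyl]methanone, via bromomagnesium phenolate 21 (not isolated)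
Conditions: EtMgBr (1.0 equiv), Et2O, 0 °C, solvent changed to toluene; then 4 (1.1 equiv), rt → 50 °C
Reagents that add atoms: none
Why: Ortho-specific C-acylation of a bromomagnesium phenolate through a magnesium-chelated transition state; only one ring position is free, so the aroyl group must enter between OH and OMOM.

Step 11
Reactants: 22 the benzophenone; 7 2-(hydroxymethyl)-3-methylbut-2-enal
Product: 23 2-({2-[3,4-bis(triisopropylsilyloxy)benzoyl]-4-geranyl-3,5-bis(methoxymethoxy)-6-prenylphenoxy}methyl)-3-methylbut-2-enal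
Conditions: PPh3, DIAD, THF, 0 °C → rt
Reagents that add atoms: none
Why: Mitsunobu etherification of the acidic ortho-acylphenol with a primary allylic alcohol; 22 has a single free OH, flanked by the aroyl- and prenyl-bearing carbons, so the position of the allyl ether is unambiguous.

Step 12
Reactants: 23 the aryl allyl ether
Product: 25 (4R)-2-[3,4-bis(triisopropylsilyloxy)benzoyl]-4-(2-formyl-3-methylbut-2-en-1-yl)-4-geranyl-3,5-bis(methoxymethoxy)-6-prenylcyclohexa-2,5-dien-1-one, via ortho-dienone 24 (not isolated)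
Conditions: [Cu((S,S)-t-Bu-box)](SbF6)2 (10 mol %; t-Bu-box = 2,2′-(propane-2,2-diyl)bis[(4S)-4-tert-butyl-4,5-dihydrooxazole]), 4 Å MS, CH2Cl2, rt → 40 °C
Reagents that add atoms: none
Why: Proposed new method: the copper dication is expected to chelate the ether oxygen and the ortho aroyl carbonyl of 23 and to accelerate the aromatic Claisen shift ([3,3]) of the 2-formylprenyl group to an ortho carbon on one arene face only, after which ortho-dienone 24 undergoes a suprafacial Cope shift ([3,3]) that carries the allyl unit and its chirality to the para, geranyl-bearing carbon; the two shifts invert the allyl termini twice, so the para carbon receives CH2 and the CMe2 terminus stays free for C1 whichever ortho carbon reacts first, and the electron-poor 2-formylallyl unit disfavours a dissociative [1,3] path; the closest known reaction types are the thermal para-Claisen (Claisen–Cope) rearrangement of 2,6-disubstituted aryl allyl ethers and the bis(oxazoline)–copper-catalysed enantioselective Claisen rearrangement of chelating 2-alkoxycarbonyl allyl vinyl ethers, which have not been combined on a fully substituted acylphloroglucinol ether; the stereocentre (4R, the later C5) is set by the catalyst in the first shift and transferred by the second, and the ligand antipode is exchanged if the first run shows the opposite sense.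

Step 13
Reactants: 25 the para-dienone
Product: 26 (4R)-2-[3,4-bis(triisopropylsilyloxy)benzoyl]-4-(2-formyl-3-methylbut-2-en-1-yl)-4-geranyl-3,5-dihydroxy-6-prenylcyclohexa-2,5-dien-1-one (one enol tautomer)
Conditions: AcOH–THF–H2O (3:1:1), 40 °C
Reagents that add atoms: none
Why: After dearomatization both MOM groups are acetals of vinylogous acids and should hydrolyse under acid mild enough to spare the aryl silyl ethers, the aldehyde and the trisubstituted alkenes.

Step 14
Reactants: 26 the dearomatized acylphloroglucinol enal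
Product: 29 (1S,5S)-3-[3,4-bis(triisopropylsilyloxy)benzoyl]-5-geranyl-4-hydroxy-8,8-dimethyl-1-prenyl-7-{[(trifluoromethylsulfonyl)oxy]methylidene}bicyclo[3.3.1]non-3-ene-2,9-dione, via dipotassium dienolate 27 (not isolated), via dipotassium aldehyde enolate 28 (not isolated)
Conditions: KN(SiMe3)2 (2.1 equiv), THF, −78 → 50 °C; then PhNTf2 (1.05 equiv), −78 → 0 °C; 1 M HCl work-up
Reagents that add atoms: N-phenylbis(trifluoromethanesulfonimide), O=S(=O)(N(c1ccccc1)S(=O)(=O)C(F)(F)F)C(F)(F)F
Why: Two equivalents of base convert 26 into its dianion, whose second, less stabilised enolate (O–C9=C1, carrying the prenyl group) adds in an intramolecular Michael reaction to the β,β-dimethyl carbon C8 of the enal, and the resulting aldehyde enolate is trapped on oxygen by PhNTf2 (tandem conjugate addition–enolate triflation). The closest known reaction type is the base-mediated alkylative dearomatization–annulation of prenylated acylphloroglucinols with α-(acyloxymethyl) enals, of which this is the ring-forming second stage. Ring B (C1–C8–C7–C6–C5–C9) closes in the 6-endo-trig mode. C1 is the only new stereocentre and is dictated by C5, because the three-atom tether C6–C7–C8 can reach C1 only from its own face (1S from 5S), while C7 stays trigonal. The step needs C-1,4- over O- and 1,2-addition and C1 over C3 as nucleophile: aldol and oxa-Michael adducts form reversibly whereas the C–C conjugate adduct is drained as the enol triflate, and C3, the central carbon of the acyl-stabilised triketonate, is far less nucleophilic and more hindered than C1. Which bridgehead carries CH2 and which CMe2 was already fixed in step 12.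

Step 15
Reactants: 29 the enol triflate
Product: 30 (1S,5S)-3-[3,4-bis(triisopropylsilyloxy)benzoyl]-5-geranyl-4-hydroxy-8,8-dimethyl-7-methylidene-1-prenylbicyclo[3.3.1]non-3-ene-2,9-dione
Conditions: Pd(OAc)2 (5 mol %), PPh3 (10 mol %), HCO2H (2 equiv), n-Bu3N (3 equiv), DMF, 60 °C
Reagents that add atoms: none
Why: Palladium-catalysed formate reduction of an enol triflate (oxidative addition to zerovalent palladium, formate exchange, decarboxylation, C–H reductive elimination) should leave the trisubstituted alkenes and the enol untouched.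

Step 16
Reactants: 30 the 7-methylidene compound; 11 (1E)-1-iodo-2,6-dimethylhepta-1,5-diene
Product: 32 3′,4′-bis-O-triisopropylsilyl oblongifolin D, (1S,5S,7S), via alkylborane 31 (not isolated)
Conditions: 9-BBN-H (3 equiv), THF, 0 °C → rt; then 11, Pd(dppf)Cl2 (10 mol %), AsPh3, aq. K3PO4, DMF, rt → 45 °C
Reagents that add atoms: none
Why: 9-BBN should hydroborate only the 1,1-disubstituted C7 methylene (anti-Markovnikov) and approach its exo face, the endo face being screened by the C2–C3–C4 bridge and its aroyl group, so that H is delivered exo and the CH2B arm ends endo (7S); B-alkyl Suzuki–Miyaura coupling with 11 then completes the geranyl chain with retention of the E geometry.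

Step 17
Reactants: 32 bis-silyl oblongifolin D
Product: 33 oblongifolin D
Conditions: Bu4NF (2.5 equiv), AcOH (3 equiv), THF, 0 °C → rt
Reagents that add atoms: none
Why: Buffered fluoride cleaves the two aryl Si–O bonds without acid, which avoids cyclisation of the enol onto the prenyl groups, and no stereocentre is touched.

**Compound list**

1 | 3,4-dihydroxybenzoic acid | OC(=O)c1ccc(O)c(O)c1 | starting material
2 | triisopropylsilyl 3,4-bis(triisopropylsilyloxy)benzoate | CC(C)[Si](OC(=O)c1ccc(O[Si](C(C)C)(C(C)C)C(C)C)c(O[Si](C(C)C)(C(C)C)C(C)C)c1)(C(C)C)C(C)C | intermediate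
3 | 3,4-bis(triisopropylsilyloxy)benzoic acid | OC(=O)c1ccc(O[Si](C(C)C)(C(C)C)C(C)C)c(O[Si](C(C)C)(C(C)C)C(C)C)c1 | intermediate
4 | 3,4-bis(triisopropylsilyloxy)benzoyl chloride | ClC(=O)c1ccc(O[Si](C(C)C)(C(C)C)C(C)C)c(O[Si](C(C)C)(C(C)C)C(C)C)c1 | intermediate
5 | diethyl 2-(propan-2-ylidene)malonate | CCOC(=O)C(=C(C)C)C(=O)OCC | starting material
6 | 2-(propan-2-ylidene)propane-1,3-diol | CC(C)=C(CO)CO | intermediate
7 | 2-(hydroxymethyl)-3-methylbut-2-enal | CC(C)=C(CO)C=O | intermediate
8 | 5-bromo-2-methylpent-2-ene | CC(C)=CCCBr | starting material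
9 | 6-methylhept-5-en-1-yne | CC(C)=CCCC#C | intermediate
10 | dimethyl[(1E)-2,6-dimethylhepta-1,5-dien-1-yl]alane | C[Al](C)/C=C(\C)CCC=C(C)C | intermediate
11 | (1E)-1-iodo-2,6-dimethylhepta-1,5-diene | I/C=C(\C)CCC=C(C)C | intermediate
12 | 1,3-bis(methoxymethoxy)benzene | COCOc1cccc(OCOC)c1 | starting material
13 | geranyl bromide, (2E)-1-bromo-3,7-dimethylocta-2,6-diene | BrC/C=C(\C)CCC=C(C)C | starting material
14 | 2,6-bis(methoxymethoxy)phenyllithium | [Li]c1c(OCOC)cccc1OCOC | intermediate
15 | 2-geranyl-1,3-bis(methoxymethoxy)benzene | COCOc1cccc(OCOC)c1C/C=C(\C)CCC=C(C)C | intermediate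
16 | 2-[4-geranyl-3,5-bis(methoxymethoxy)phenyl]-4,4,5,5-tetramethyl-1,3,2-dioxaborolane | COCOc1cc(B2OC(C)(C)C(C)(C)O2)cc(OCOC)c1C/C=C(\C)CCC=C(C)C | intermediate
17 | 4-geranyl-3,5-bis(methoxymethoxy)phenol | COCOc1cc(O)cc(OCOC)c1C/C=C(\C)CCC=C(C)C | intermediate
18 | prenyl bromide, 1-bromo-3-methylbut-2-ene | CC(C)=CCBr | starting material
19 | sodium 4-geranyl-3,5-bis(methoxymethoxy)phenolate | [Na+].[O-]c1cc(OCOC)c(C/C=C(\C)CCC=C(C)C)c(OCOC)c1 | intermediate
20 | 4-geranyl-3,5-bis(methoxymethoxy)-2-prenylphenol | COCOc1cc(O)c(CC=C(C)C)c(OCOC)c1C/C=C(\C)CCC=C(C)C | intermediate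
21 | bromomagnesium 4-geranyl-3,5-bis(methoxymethoxy)-2-prenylphenolate | COCOc1cc(O[Mg]Br)c(CC=C(C)C)c(OCOC)c1C/C=C(\C)CCC=C(C)C | intermediate
22 | [3-geranyl-6-hydroxy-2,4-bis(methoxymethoxy)-5-prenylphenyl][3,4-bis(triisopropylsilyloxy)phenyl]methanone | COCOc1c(C(=O)c2ccc(O[Si](C(C)C)(C(C)C)C(C)C)c(O[Si](C(C)C)(C(C)C)C(C)C)c2)c(O)c(CC=C(C)C)c(OCOC)c1C/C=C(\C)CCC=C(C)C | intermediate
23 | 2-({2-ArCO-4-geranyl-3,5-bis(methoxymethoxy)-6-prenylphenoxy}methyl)-3-methylbut-2-enal | COCOc1c(C(=O)c2ccc(O[Si](C(C)C)(C(C)C)C(C)C)c(O[Si](C(C)C)(C(C)C)C(C)C)c2)c(OCC(C=O)=C(C)C)c(CC=C(C)C)c(OCOC)c1C/C=C(\C)CCC=C(C)C | intermediate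
24 | (6S)-2-ArCO-6-(3-formyl-2-methylbut-3-en-2-yl)-4-geranyl-3,5-bis(methoxymethoxy)-6-prenylcyclohexa-2,4-dien-1-one | COCOC1=C(C/C=C(\C)CCC=C(C)C)C(OCOC)=C(C(=O)c2ccc(O[Si](C(C)C)(C(C)C)C(C)C)c(O[Si](C(C)C)(C(C)C)C(C)C)c2)C(=O)[C@@]1(CC=C(C)C)C(C)(C)C(C=O)=C | intermediate
25 | (4R)-2-ArCO-4-(2-formyl-3-methylbut-2-en-1-yl)-4-geranyl-3,5-bis(methoxymethoxy)-6-prenylcyclohexa-2,5-dien-1-one | O=CC(=C(C)C)C[C@]1(C/C=C(\C)CCC=C(C)C)C(OCOC)=C(CC=C(C)C)C(=O)C(C(=O)c2ccc(O[Si](C(C)C)(C(C)C)C(C)C)c(O[Si](C(C)C)(C(C)C)C(C)C)c2)=C1OCOC | intermediate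
26 | (4R)-2-ArCO-4-(2-formyl-3-methylbut-2-en-1-yl)-4-geranyl-3,5-dihydroxy-6-prenylcyclohexa-2,5-dien-1-one | O=CC(=C(C)C)C[C@]1(C/C=C(\C)CCC=C(C)C)C(O)=C(CC=C(C)C)C(=O)C(C(=O)c2ccc(O[Si](C(C)C)(C(C)C)C(C)C)c(O[Si](C(C)C)(C(C)C)C(C)C)c2)=C1O | intermediate
27 | dipotassium dienolate of 26 | [K+].[K+].O=CC(=C(C)C)C[C@]1(C/C=C(\C)CCC=C(C)C)C([O-])=C(CC=C(C)C)C(=O)C(C(=O)c2ccc(O[Si](C(C)C)(C(C)C)C(C)C)c(O[Si](C(C)C)(C(C)C)C(C)C)c2)=C1[O-] | intermediate
28 | dipotassium salt of the (1S,5S)-bicyclic Michael adduct (C7 aldehyde enolate and triketonate) | [K+].[K+].[O-]C=C1C[C@]2(C/C=C(\C)CCC=C(C)C)C(=O)[C@@](CC=C(C)C)(C(=O)C(C(=O)c3ccc(O[Si](C(C)C)(C(C)C)C(C)C)c(O[Si](C(C)C)(C(C)C)C(C)C)c3)=C2[O-])C1(C)C | intermediate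
29 | (1S,5S)-3-ArCO-5-geranyl-4-hydroxy-8,8-dimethyl-1-prenyl-7-{[(trifluoromethylsulfonyl)oxy]methylidene}bicyclo[3.3.1]non-3-ene-2,9-dione | O=S(=O)(OC=C1C[C@]2(C/C=C(\C)CCC=C(C)C)C(=O)[C@@](CC=C(C)C)(C(=O)C(C(=O)c3ccc(O[Si](C(C)C)(C(C)C)C(C)C)c(O[Si](C(C)C)(C(C)C)C(C)C)c3)=C2O)C1(C)C)C(F)(F)F | intermediate
30 | (1S,5S)-3-ArCO-5-geranyl-4-hydroxy-8,8-dimethyl-7-methylidene-1-prenylbicyclo[3.3.1]non-3-ene-2,9-dione | C=C1C[C@]2(C/C=C(\C)CCC=C(C)C)C(=O)[C@@](CC=C(C)C)(C(=O)C(C(=O)c3ccc(O[Si](C(C)C)(C(C)C)C(C)C)c(O[Si](C(C)C)(C(C)C)C(C)C)c3)=C2O)C1(C)C | intermediate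
31 | (1S,5S,7S)-7-[(9-borabicyclo[3.3.1]nonan-9-yl)methyl] derivative of 30 with the enol held as its 9-BBN borinate | B4(C5CCCC4CCC5)C[C@H]1C[C@]2(C/C=C(\C)CCC=C(C)C)C(=O)[C@@](CC=C(C)C)(C(=O)C(C(=O)c3ccc(O[Si](C(C)C)(C(C)C)C(C)C)c(O[Si](C(C)C)(C(C)C)C(C)C)c3)=C2OB6C7CCCC6CCC7)C1(C)C | intermediate
32 | 3′,4′-bis-O-triisopropylsilyl oblongifolin D, (1S,5S,7S) | CC(C)=CCC/C(C)=C/C[C@H]1C[C@]2(C/C=C(\C)CCC=C(C)C)C(=O)[C@@](CC=C(C)C)(C(=O)C(C(=O)c3ccc(O[Si](C(C)C)(C(C)C)C(C)C)c(O[Si](C(C)C)(C(C)C)C(C)C)c3)=C2O)C1(C)C | intermediate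
33 | oblongifolin D, (1S,5S,7S) | CC(C)=CCC/C(C)=C/C[C@H]1C[C@]2(C/C=C(\C)CCC=C(C)C)C(=O)[C@@](CC=C(C)C)(C(=O)C(C(=O)c3ccc(O)c(O)c3)=C2O)C1(C)C | target

**Count and risks**

Total: 17 steps. Longest linear sequence: 11 steps (steps 7–17, from 12).

Steps most likely to fail:

1. Step 12 (Claisen–Cope relay under chiral copper catalysis). The Lewis acid may be bound unproductively by the aldehyde and MOM oxygens, so that only the racemic thermal rearrangement proceeds, or it may ionise the ether to an allyl cation–phenolate pair and scramble the allyl termini. Fallback with known chemistry, setting out from 23: the thermal para-Claisen rearrangement (toluene, 110–130 °C) should give the racemic para-dienone F1. Condensation of its aldehyde with purchased (1R,2R)-N,N′-dimethyl-1,2-diphenylethane-1,2-diamine (4 Å MS, CH2Cl2) gives two diastereomeric imidazolidines, of which the (4R)-configured aminal F2 is separated by chromatography. Aqueous AcOH–THF then cleaves the aminal together with both MOM groups, and the route is rejoined at 26.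

2. Step 14 (key Michael closure with triflate trapping). The hindered dienolate may add through oxygen or through the aroyl-bearing C3, or conjugate addition to the β,β-disubstituted enal may be too slow and the dianion may decay; triflation may also occur on the triketone oxygen. Fallback, setting out from 25: ring closure under acid rather than base. Formic acid in CH2Cl2 at 0 °C with short contact time should cleave the MOM acetals and let the enol add to the protonated enal under thermodynamic control (1,2-adducts revert, the 1,4-adduct accumulates), giving the bicyclic trione aldehyde F3 as C7 epimers. Separate treatment of F3 with KN(SiMe3)2 (2.1 equiv) and PhNTf2 converges on 29.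

3. Step 10 (C-acylation of the hindered phenolate). Acylation may occur on oxygen instead of carbon, and the magnesium halide formed may strip the MOM group next to the new ketone, which would destroy the single-OH control used in step 11. Fallback, setting out from 20: the bromomagnesium phenolate is added to an aldehyde instead of an acid chloride. 3,4-Bis(triisopropylsilyloxy)benzaldehyde F4 (from purchased 3,4-dihydroxybenzaldehyde, TIPSCl, imidazole, DMF) should give, by ortho-specific hydroxyalkylation in toluene, the diaryl carbinol F5, which is oxidised with MnO2 (CH2Cl2, rt) to rejoin the route at 22.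

Further compounds
F1 | step 12 | racemic 2-ArCO-4-(2-formyl-3-methylbut-2-en-1-yl)-4-geranyl-3,5-bis(methoxymethoxy)-6-prenylcyclohexa-2,5-dien-1-one | O=CC(=C(C)C)CC1(C/C=C(\C)CCC=C(C)C)C(OCOC)=C(CC=C(C)C)C(=O)C(C(=O)c2ccc(O[Si](C(C)C)(C(C)C)C(C)C)c(O[Si](C(C)C)(C(C)C)C(C)C)c2)=C1OCOC
F2 | step 12 | (4R,5R)-1,3-dimethyl-4,5-diphenylimidazolidin-2-yl aminal of (4R)-25 | CC(C)=C(C[C@]1(C/C=C(\C)CCC=C(C)C)C(OCOC)=C(CC=C(C)C)C(=O)C(C(=O)c2ccc(O[Si](C(C)C)(C(C)C)C(C)C)c(O[Si](C(C)C)(C(C)C)C(C)C)c2)=C1OCOC)C3N(C)[C@H](c4ccccc4)[C@@H](c4ccccc4)N3C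
F3 | step 14 | (1S,5S)-3-ArCO-7-formyl-5-geranyl-4-hydroxy-8,8-dimethyl-1-prenylbicyclo[3.3.1]non-3-ene-2,9-dione, C7 epimers | O=CC1C[C@]2(C/C=C(\C)CCC=C(C)C)C(=O)[C@@](CC=C(C)C)(C(=O)C(C(=O)c3ccc(O[Si](C(C)C)(C(C)C)C(C)C)c(O[Si](C(C)C)(C(C)C)C(C)C)c3)=C2O)C1(C)C
F4 | step 10 | 3,4-bis(triisopropylsilyloxy)benzaldehyde | O=Cc1ccc(O[Si](C(C)C)(C(C)C)C(C)C)c(O[Si](C(C)C)(C(C)C)C(C)C)c1
F5 | step 10 | [3-geranyl-6-hydroxy-2,4-bis(methoxymethoxy)-5-prenylphenyl][3,4-bis(triisopropylsilyloxy)phenyl]methanol, racemic at the carbinol | COCOc1c(C(O)c2ccc(O[Si](C(C)C)(C(C)C)C(C)C)c(O[Si](C(C)C)(C(C)C)C(C)C)c2)c(O)c(CC=C(C)C)c(OCOC)c1C/C=C(\C)CCC=C(C)C
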